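**Retrosynthetic overview**

1. Numbering as in labdanes: ring A = C1–C5 and C10 (C4 = CMe2), ring B = C5–C10 (C8=C9), side chain C11–C16, C20 = CH2OH on C13. The butenolide is joined last at C15 by a vinylogous aldol condensation; C12–C13 comes from a B-alkyl Suzuki–Miyaura coupling of a (Z)-vinyl iodide made from but-2-yne-1,4-diol; C9–C11 comes from Stille vinylation of the C9 enol triflate.
2. Ring A is disconnected at C3–C4: hydrogen-atom transfer to an isopropenyl group on C5 gives the tertiary C4 radical, which closes onto C3 of a vinyl sulfone arm on C10 (6-endo Giese cyclization). The sulfone on C2 is a temporary activating group, removed three steps later.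
3. Enabling feature: in ring A the quaternary C4 with its two methyl groups is bonded to the ring-fusion methine C5, so it is an isopropenyl group plus one hydrogen atom. With the C8 methyl and an oxygen at C9, ring B is then the ring of (R)-carvone, whose C5 stereocenter directs the two alkylations that build quaternary C10.
4. Order of ring formation: ring B (from carvone) → ring A (step 3) → butenolide ring (bought as 4-methylfuran-2(5H)-one, attached in step 11).

Key step: step 3

Remark: the epimer mixtures at C6 of 3 and at the sulfone-bearing carbon of 7, 9 and 10 are carried on without separation, because both centers are erased later (steps 2 and 6).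

**Route**

Step 1
Reactants: 1 (R)-(−)-carvone
Product: 3 (5R)-2,6-dimethyl-5-(prop-1-en-2-yl)cyclohex-2-en-1-one (6-methylcarvone; both C6 epimers), via lithium dienolate 2 (not isolated)
Conditions: LiN(iPr)2, THF, −78 °C; MeI, −78 → 0 °C
Reagents that add atoms: iodomethane, CI
Why: Kinetic deprotonation of the cross-conjugated enone at C6 and SN2 methylation of the lithium dienolate (enolate alkylation) install the methyl group that becomes the C10 methyl, and the C6 configuration is left uncontrolled because it is erased on the next enolisation.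

Step 2
Reactants: 3 6-methylcarvone; 4 2,3-bis(phenylsulfonyl)prop-1-ene
Product: 6 (5S,6S)-2,6-dimethyl-6-[2-(phenylsulfonyl)prop-2-en-1-yl]-5-(prop-1-en-2-yl)cyclohex-2-en-1-one (C6 methyl cis to the isopropenyl group), via lithium dienolate 5 (not isolated)
Conditions: LiN(iPr)2, THF/DMPU, −78 → 0 °C; then 4, −78 → 0 °C
Reagents that add atoms: none
Why: The tetrasubstituted lithium dienolate adds to the terminal CH2 of 4 and benzenesulfinate is lost (conjugate addition–elimination, a formal SN2′ allylation), and the electrophile should enter the enolate face anti to the neighbouring isopropenyl group, so that the new quaternary center carries its methyl cis and the sulfonylallyl arm trans to that group (substrate control by the carvone stereocenter).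

Step 3
Reactants: 6 sulfonylallyl ketone
Product: 7 (4aS,8aS)-2,5,5,8a-tetramethyl-7-(phenylsulfonyl)-4a,5,6,7,8,8a-hexahydronaphthalen-1(4H)-one (trans-fused; both C7 epimers)
Conditions: Fe(acac)3 (0.3 equiv), PhSiH3 (2.5 equiv), EtOH/HOCH2CH2OH, 60 °C, high dilution
Reagents that add atoms: none
Why: Fe(acac)3 and PhSiH3 generate an iron hydride that transfers a hydrogen atom to the CH2 terminus of the electron-rich isopropenyl group, so that the Markovnikov tertiary radical at C4 already carries both methyl groups; this nucleophilic radical adds to the unsubstituted terminus C3 of the vinyl sulfone arm, and the α-sulfonyl radical at C2 is reduced and protonated by the alcohol solvent. The closest known reaction type is the iron-mediated reductive olefin coupling, a Giese-type radical conjugate addition started by metal-hydride hydrogen-atom transfer, here used intramolecularly. Ring A closes in the 6-endo-trig mode with respect to the acceptor alkene, which is the normal conjugate-addition regiochemistry, whereas 5-exo attack would have to form a bond to the fully substituted sulfonyl-bearing carbon and give an unstabilised primary radical. No stereocenter of the target is made in this step: C5 comes from carvone and C10 from step 2, and because the radical-bearing carbon on C5 and the acceptor arm on C10 are trans and both equatorial they can only bridge to the trans-fused decalin with the C10 methyl axial; the new sulfone-bearing center C2 forms as a mixture and is erased in step 6. The step needs hydrogen-atom transfer to the isopropenyl group in preference to the enone and the vinyl sulfone, and cyclisation faster than reduction of the tertiary radical; the first should be secured by the higher reactivity of electron-rich 1,1-disubstituted alkenes toward the iron hydride, the second by the polarity-matched six-membered closure under high dilution.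

Step 4
Reactants: 7 bicyclic enone sulfone
Product: 9 (4aS,8aS)-2,5,5,8a-tetramethyl-7-(phenylsulfonyl)-3,4,4a,5,6,7,8,8a-octahydronaphthalen-1-yl trifluoromethanesulfonate, via lithium enolate 8 (not isolated)
Conditions: LiBH(s-Bu)3, THF, −78 °C; then PhNTf2, −78 → 0 °C
Reagents that add atoms: N-phenylbis(trifluoromethanesulfonimide), O=S(=O)(N(c1ccccc1)S(=O)(=O)C(F)(F)F)C(F)(F)F
Why: The bulky borohydride delivers hydride to the unsubstituted β-carbon of the hindered enone (conjugate reduction), and the enolate, which can only be the C8=C9 regioisomer because C10 is quaternary, is trapped on oxygen by PhNTf2 (enol triflate formation) without setting a stereocenter.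

Step 5
Reactants: 9 enol triflate
Product: 10 (4aS,8aS)-1-ethenyl-2,5,5,8a-tetramethyl-7-(phenylsulfonyl)-3,4,4a,5,6,7,8,8a-octahydronaphthalene
Conditions: CH2=CHSnBu3, Pd(PPh3)4 (5 mol %), LiCl, THF, reflux
Reagents that add atoms: tributyl(vinyl)stannane, C=C[Sn](CCCC)(CCCC)CCCC
Why: Stille cross-coupling of the vinyl triflate with the vinylstannane, with LiCl to assist transmetalation, forms the C9–C11 bond and leaves the sulfone and the ring fusion untouched.

Step 6
Reactants: 10 diene sulfone
Product: 11 (4aS,8aS)-1-ethenyl-2,5,5,8a-tetramethyl-3,4,4a,5,6,7,8,8a-octahydronaphthalene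
Conditions: Na/Hg (6% Na), Na2HPO4, MeOH/THF, −20 °C → rt
Reagents that add atoms: none
Why: Single-electron reduction of the alkyl phenyl sulfone cleaves the C2–S bond and the carbanion is protonated (reductive desulfonylation), which removes the activating group together with the only uncontrolled stereocenter of the bicycle.

Step 7
Reactants: 12 but-2-yne-1,4-diol (3 equiv)
Product: 13 4-[(tert-butyldimethylsilyl)oxy]but-2-yn-1-ol
Conditions: TBSCl (1 equiv), imidazole, THF/DMF, 0 °C → rt
Reagents that add atoms: tert-butyldimethylsilyl chloride, CC(C)(C)[Si](C)(C)Cl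
Why: Monosilylation of the symmetrical diol used in excess (silyl ether formation) differentiates the two hydroxyl groups, and no stereocenter is involved.

Step 8
Reactants: 13 monosilylated butynediol
Product: 15 (2Z)-4-[(tert-butyldimethylsilyl)oxy]-3-iodobut-2-en-1-ol, via cyclic vinylalanate 14 (not isolated)
Conditions: NaAlH2(OCH2CH2OMe)2, THF, 0 °C → rt; then I2, THF, −78 °C
Reagents that add atoms: iodine, II
Why: The aluminium alkoxide of the free propargylic hydroxyl delivers hydride intramolecularly in a trans-hydroalumination that places aluminium on the distal alkyne carbon in a five-membered alanate, and iodinolysis with retention gives the (Z)-vinyl iodide whose geometry fixes the later C13=C14 alkene (hydroxyl-directed hydroalumination–iodination).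

Step 9
Reactants: 11 vinyl decalin; 15 (Z)-vinyl iodide
Product: 17 (2E)-4-[(tert-butyldimethylsilyl)oxy]-3-{2-[(4aS,8aS)-2,5,5,8a-tetramethyl-3,4,4a,5,6,7,8,8a-octahydronaphthalen-1-yl]ethyl}but-2-en-1-ol, via alkylborane 16 (not isolated)
Conditions: 11, 9-BBN-H, THF, rt → 50 °C; then 15, PdCl2(dppf) (5 mol %), AsPh3, Cs2CO3, DMF/H2O, rt
Reagents that add atoms: none
Why: The borane adds anti-Markovnikov to the monosubstituted vinyl group, the tetrasubstituted ring alkene being inert, and the primary alkylborane couples with the vinyl iodide with retention of alkene geometry (B-alkyl Suzuki–Miyaura coupling), which forms the C12–C13 bond and the (E)-trisubstituted alkene.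

Step 10
Reactants: 17 allylic alcohol
Product: 18 (2E)-4-[(tert-butyldimethylsilyl)oxy]-3-{2-[(4aS,8aS)-2,5,5,8a-tetramethyl-3,4,4a,5,6,7,8,8a-octahydronaphthalen-1-yl]ethyl}but-2-enal
Conditions: MnO2, CH2Cl2, rt
Reagents that add atoms: none
Why: The heterogeneous oxidant should oxidise the allylic alcohol chemoselectively to the enal without moving or isomerising the double bond (allylic alcohol oxidation).

Step 11
Reactants: 18 enal; 19 4-methylfuran-2(5H)-one
Product: 22 (5Z)-5-[(2E)-4-[(tert-butyldimethylsilyl)oxy]-3-{2-[(4aS,8aS)-2,5,5,8a-tetramethyl-3,4,4a,5,6,7,8,8a-octahydronaphthalen-1-yl]ethyl}but-2-en-1-ylidene]-4-methylfuran-2(5H)-one (silyl ether of the target), via silyloxyfuran 20 (not isolated), via silyl aldol adduct 21 (not isolated)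
Conditions: 19, TBSOTf, iPr2NEt, CH2Cl2, 0 °C; then 18, −78 → 0 °C; then DBU, rt
Reagents that add atoms: none
Why: The butenolide is silylated to the 2-silyloxyfuran, which adds through C5 to the silyl-activated aldehyde (vinylogous Mukaiyama aldol addition), and DBU then removes the acidic C5 proton and expels silanolate (E1cB elimination) to give the ylidene butenolide, the (Z)-isomer being expected because it avoids the clash between the side chain and the C4 methyl group.

Step 12
Reactants: 22 silyl ether of the target
Product: 23 (5Z)-5-[(2E)-4-hydroxy-3-{2-[(4aS,8aS)-2,5,5,8a-tetramethyl-3,4,4a,5,6,7,8,8a-octahydronaphthalen-1-yl]ethyl}but-2-en-1-ylidene]-4-methylfuran-2(5H)-one (CNP0288110.2)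
Conditions: HF·pyridine, pyridine, THF, 0 °C
Reagents that add atoms: none
Why: Buffered fluoride cleavage of the primary allylic silyl ether (desilylation) should free the alcohol without ionising the allylic position or opening the butenolide.

**Compound list**

1 | (R)-(−)-carvone, (5R)-2-methyl-5-(prop-1-en-2-yl)cyclohex-2-en-1-one | O=C1C(C)=CC[C@@H](C(C)=C)C1 | starting material
2 | lithium 6-methyl-3-(prop-1-en-2-yl)cyclohexa-1,5-dien-1-olate (kinetic dienolate of 1, stereocenter as in 1) | [Li]OC1=C[C@H](C(C)=C)CC=C1C | intermediate (not isolated)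
3 | (5R)-2,6-dimethyl-5-(prop-1-en-2-yl)cyclohex-2-en-1-one (both C6 epimers) | O=C1C(C)=CC[C@@H](C(C)=C)C1C | intermediate
4 | 2,3-bis(phenylsulfonyl)prop-1-ene | C=C(CS(=O)(=O)c1ccccc1)S(=O)(=O)c1ccccc1 | starting material
5 | lithium 2,6-dimethyl-3-(prop-1-en-2-yl)cyclohexa-1,5-dien-1-olate (dienolate of 3) | [Li]OC1=C(C)[C@H](C(C)=C)CC=C1C | intermediate (not isolated)
6 | (5S,6S)-2,6-dimethyl-6-[2-(phenylsulfonyl)prop-2-en-1-yl]-5-(prop-1-en-2-yl)cyclohex-2-en-1-one | O=C1C(C)=CC[C@@H](C(C)=C)[C@]1(C)CC(=C)S(=O)(=O)c1ccccc1 | intermediate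
7 | (4aS,8aS)-2,5,5,8a-tetramethyl-7-(phenylsulfonyl)-4a,5,6,7,8,8a-hexahydronaphthalen-1(4H)-one (trans-fused, C7 epimers) | O=C1C(C)=CC[C@H]2C(C)(C)CC(S(=O)(=O)c3ccccc3)C[C@]12C | intermediate
8 | lithium (4aS,8aS)-2,5,5,8a-tetramethyl-7-(phenylsulfonyl)-3,4,4a,5,6,7,8,8a-octahydronaphthalen-1-olate | [Li]OC1=C(C)CC[C@H]2C(C)(C)CC(S(=O)(=O)c3ccccc3)C[C@]12C | intermediate (not isolated)
9 | (4aS,8aS)-2,5,5,8a-tetramethyl-7-(phenylsulfonyl)-3,4,4a,5,6,7,8,8a-octahydronaphthalen-1-yl trifluoromethanesulfonate | O=S(=O)(OC1=C(C)CC[C@H]2C(C)(C)CC(S(=O)(=O)c3ccccc3)C[C@]12C)C(F)(F)F | intermediate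
10 | (4aS,8aS)-1-ethenyl-2,5,5,8a-tetramethyl-7-(phenylsulfonyl)-3,4,4a,5,6,7,8,8a-octahydronaphthalene | C=CC1=C(C)CC[C@H]2C(C)(C)CC(S(=O)(=O)c3ccccc3)C[C@]12C | intermediate
11 | (4aS,8aS)-1-ethenyl-2,5,5,8a-tetramethyl-3,4,4a,5,6,7,8,8a-octahydronaphthalene | C=CC1=C(C)CC[C@H]2C(C)(C)CCC[C@]12C | intermediate
12 | but-2-yne-1,4-diol | OCC#CCO | starting material
13 | 4-[(tert-butyldimethylsilyl)oxy]but-2-yn-1-ol | OCC#CCO[Si](C)(C)C(C)(C)C | intermediate
14 | sodium cyclic vinylalanate (five-membered ring Al–O–CH2–CH=C, aluminium on the carbon bearing CH2OTBS, two 2-methoxyethoxy ligands) | [Na+].COCCO[Al-]1(OCCOC)OCC=C1CO[Si](C)(C)C(C)(C)C | intermediate (not isolated)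
15 | (2Z)-4-[(tert-butyldimethylsilyl)oxy]-3-iodobut-2-en-1-ol | OC\C=C(\CO[Si](C)(C)C(C)(C)C)I | intermediate
16 | 9-{2-[(4aS,8aS)-2,5,5,8a-tetramethyl-3,4,4a,5,6,7,8,8a-octahydronaphthalen-1-yl]ethyl}-9-borabicyclo[3.3.1]nonane | C(CC1=C(C)CC[C@H]2C(C)(C)CCC[C@]12C)B1C2CCCC1CCC2 | intermediate (not isolated)
17 | (2E)-4-[(tert-butyldimethylsilyl)oxy]-3-{2-[(4aS,8aS)-2,5,5,8a-tetramethyl-3,4,4a,5,6,7,8,8a-octahydronaphthalen-1-yl]ethyl}but-2-en-1-ol | OC\C=C(\CO[Si](C)(C)C(C)(C)C)CCC1=C(C)CC[C@H]2C(C)(C)CCC[C@]12C | intermediate
18 | (2E)-4-[(tert-butyldimethylsilyl)oxy]-3-{2-[(4aS,8aS)-2,5,5,8a-tetramethyl-3,4,4a,5,6,7,8,8a-octahydronaphthalen-1-yl]ethyl}but-2-enal | O=C\C=C(\CO[Si](C)(C)C(C)(C)C)CCC1=C(C)CC[C@H]2C(C)(C)CCC[C@]12C | intermediate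
19 | 4-methylfuran-2(5H)-one | CC1=CC(=O)OC1 | starting material
20 | tert-butyldimethyl[(4-methylfuran-2-yl)oxy]silane | CC1=COC(O[Si](C)(C)C(C)(C)C)=C1 | intermediate (not isolated)
21 | 5-[(2E)-1,4-bis[(tert-butyldimethylsilyl)oxy]-3-{2-[(4aS,8aS)-2,5,5,8a-tetramethyl-3,4,4a,5,6,7,8,8a-octahydronaphthalen-1-yl]ethyl}but-2-en-1-yl]-4-methylfuran-2(5H)-one (diastereomer mixture at the two new centers) | CC1=CC(=O)OC1C(O[Si](C)(C)C(C)(C)C)\C=C(\CO[Si](C)(C)C(C)(C)C)CCC1=C(C)CC[C@H]2C(C)(C)CCC[C@]12C | intermediate (not isolated)
22 | (5Z)-5-[(2E)-4-[(tert-butyldimethylsilyl)oxy]-3-{2-[(4aS,8aS)-2,5,5,8a-tetramethyl-3,4,4a,5,6,7,8,8a-octahydronaphthalen-1-yl]ethyl}but-2-en-1-ylidene]-4-methylfuran-2(5H)-one | CC1=CC(=O)O/C1=C\C=C(\CO[Si](C)(C)C(C)(C)C)CCC1=C(C)CC[C@H]2C(C)(C)CCC[C@]12C | intermediate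
23 | (5Z)-5-[(2E)-4-hydroxy-3-{2-[(4aS,8aS)-2,5,5,8a-tetramethyl-3,4,4a,5,6,7,8,8a-octahydronaphthalen-1-yl]ethyl}but-2-en-1-ylidene]-4-methylfuran-2(5H)-one | CC1=CC(=O)O/C1=C\C=C(\CO)CCC1=C(C)CC[C@H]2C(C)(C)CCC[C@]12C | target

**Step count and risks**

Total step count: 12. Longest linear sequence: 10 steps (steps 1–6 and 9–12).

Steps most likely to fail:

Step 3 (key step). What may go wrong: hydrogen-atom transfer to the vinyl sulfone or the enone instead of the isopropenyl group, or reduction of the tertiary radical before it cyclises, so that the isopropenyl group is merely hydrogenated. The fallback sets out from 6 and returns at 7, and makes the same radical by a polar/tin sequence. Markovnikov addition of HBr (HBr in AcOH, CH2Cl2, 0 °C) to the isopropenyl group, the only electron-rich alkene of 6, should give the tertiary bromide F1. Slow addition of Bu3SnH and AIBN to F1 in refluxing benzene at high dilution then abstracts bromine, and the C4 radical should close onto the vinyl sulfone in the same 6-endo mode to give 7.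

Step 11. What may go wrong: enolisation of the enal toward C12 or C20 under the silyl triflate/amine conditions with loss of the C13=C14 geometry, and incomplete or unselective elimination that leaves E/Z mixtures at the exocyclic alkene. The fallback sets out from 18 and returns at 22, and builds the lactone ring on an alkyne instead. Colvin homologation (Me3SiCHN2, LiN(iPr)2, THF, −78 °C → rt) should convert the aldehyde into the enyne F2. Coupling of F2 with (2Z)-3-iodobut-2-enoic acid (C/C(I)=C/C(O)=O) under PdCl2(PPh3)2, CuI and Et3N in MeCN, a Sonogashira coupling followed by 5-exo-dig attack of the carboxylate on the alkyne, should then give the (Z)-ylidene butenolide 22 directly.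

Step 2. What may go wrong: sluggish bond formation at the hindered tetrasubstituted enolate, further conjugate addition of enolate to the vinyl sulfone of the product, or lower facial selectivity with this large electrophile. The fallback sets out from 3 and returns at 6, and installs the arm and the sulfonyl group separately. Alkylation of the dienolate of 3 with 2,3-dibromopropene (LiN(iPr)2, THF/DMPU, −78 → 0 °C), a plain allylic SN2 reaction, should give the 2-bromoallyl ketone F3 with the arm anti to the isopropenyl group. Copper-catalysed coupling of the vinyl bromide of F3 with PhSO2Na (CuI, N,N′-dimethylethylenediamine, DMSO, 90 °C) then gives 6.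

Further compounds
F1 | step 3 | 5-(2-bromopropan-2-yl)-2,6-dimethyl-6-[2-(phenylsulfonyl)prop-2-en-1-yl]cyclohex-2-en-1-one (ring stereocenters arranged as in 6) | O=C1C(C)=CC[C@@H](C(C)(C)Br)[C@]1(C)CC(=C)S(=O)(=O)c1ccccc1
F2 | step 11 | tert-butyldimethyl{[(2E)-2-{2-[(4aS,8aS)-2,5,5,8a-tetramethyl-3,4,4a,5,6,7,8,8a-octahydronaphthalen-1-yl]ethyl}pent-2-en-4-yn-1-yl]oxy}silane | C#C\C=C(\CO[Si](C)(C)C(C)(C)C)CCC1=C(C)CC[C@H]2C(C)(C)CCC[C@]12C
F3 | step 2 | 6-(2-bromoprop-2-en-1-yl)-2,6-dimethyl-5-(prop-1-en-2-yl)cyclohex-2-en-1-one (ring stereocenters arranged as in 6) | O=C1C(C)=CC[C@@H](C(C)=C)[C@]1(C)CC(Br)=C
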